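**Strategy.** Everything rests on annulating ring A (C1–C4) onto a ring-B enal, (R)-5-methylcyclohex-1-ene-1-carbaldehyde, by a Michael–aldol condensation with methyl acetoacetate; the tetramic acid is closed last by Lacey–Dieckmann cyclisation. Ring B is not made as a six-membered ring: (R)-citronellal and a vinyl unit are closed by metathesis to a cycloheptenol, whose trans epoxy silyl ether undergoes a Lewis-acid semipinacol ring contraction. The key step exploits that C4a of ring B carries the exocyclic ring-A carbon C4: in the precursor C4 is a ring member between C4a and C5, and the 1,2-shift of C5 to C4a forms ring B, expels C4 as the formyl group and leaves oxygen on C8a for elimination.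

Key step: step 5

Numbering: atoms carry the decalin numbering of the target (C1 quaternary, C2 dienyl-bearing, C3=C4, C4a, C5, C6 methyl-bearing, C7, C8, C8a); precursor atoms are named by the target atom they become.

Assumption: in step 6 the quinine-derived primary amine is taken as the catalyst antipode that reinforces the intrinsic axial attack cis to the C6 methyl; if it proves mismatched, its quinidine-derived pseudoenantiomer is used.

Step 1
Reactants: 1 (R)-citronellal; 2 vinylmagnesium bromide
Product: 3 (5R)-5,9-dimethyldeca-1,8-dien-3-ol (both C3 epimers)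
Conditions: THF, −78 to 0 °C; aq NH4Cl
Reagents that add atoms: none
Why: Grignard addition to the aldehyde; the new carbinol centre is uncontrolled and is destroyed in step 5.

Step 2
Reactants: 3 (5R)-5,9-dimethyldeca-1,8-dien-3-ol
Product: 4 tert-butyl{[(5R)-5,9-dimethyldeca-1,8-dien-3-yl]oxy}dimethylsilane (both C3 epimers)
Conditions: TBSCl, imidazole, DMF, rt
Reagents that add atoms: tert-butyldimethylsilyl chloride (TBSCl), CC(C)(C)[Si](C)(C)Cl
Why: Silylation of the secondary allylic alcohol provides the silyl ether needed for anti epoxidation and for the rearrangement.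

Step 3
Reactants: 4 tert-butyl{[(5R)-5,9-dimethyldeca-1,8-dien-3-yl]oxy}dimethylsilane
Product: 5 tert-butyl(dimethyl){[(6R)-6-methylcyclohept-2-en-1-yl]oxy}silane (both C1 epimers)
Conditions: second-generation Grubbs catalyst RuCl2(=CHPh)(PCy3)(H2IMes) (3 mol %), CH2Cl2 (0.01 M), 40 °C
Reagents that add atoms: none
Why: Ring-closing metathesis between the vinyl group and the trisubstituted alkene should close the seven-membered ring with loss of isobutene.

Step 4
Reactants: 5 tert-butyl(dimethyl){[(6R)-6-methylcyclohept-2-en-1-yl]oxy}silane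
Product: 6 tert-butyl(dimethyl){[(4R)-4-methyl-8-oxabicyclo[5.1.0]octan-2-yl]oxy}silane with the epoxide trans to the silyloxy group (both epimers at the silyloxy carbon)
Conditions: mCPBA, NaHCO3, CH2Cl2, 0 °C
Reagents that add atoms: 3-chloroperoxybenzoic acid (mCPBA), OOC(=O)c1cccc(Cl)c1
Why: Prilezhaev epoxidation should occur anti to the bulky allylic silyloxy group in both epimeric series, giving the trans epoxy silyl ether.

Step 5
Reactants: 6 trans epoxy silyl ether
Product: 8 (5R)-5-methylcyclohex-1-ene-1-carbaldehyde, via β-siloxy aldehyde 7 (not isolated)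
Conditions: MeAl(OC6H2-4-Br-2,6-t-Bu2)2 (20 mol %), CH2Cl2, −78 to −20 °C; then DBU, rt
Reagents that add atoms: none
Why: The aluminium Lewis acid binds the epoxide oxygen, the C4a–O bond ionises and the antiperiplanar ring bond C4–C5 migrates to C4a with inversion while the silyloxy oxygen stabilises the developing charge at C4; silyl transfer to the C8a oxygen then gives β-siloxy aldehyde 7 (semipinacol rearrangement; closest known type: organoaluminium-promoted rearrangement of 2,3-epoxy silyl ethers to β-siloxy aldehydes). Ring B is closed by this 1,2-alkyl shift, a one-carbon ring contraction of the cycloheptane in which the expelled ring carbon becomes the formyl carbon C4. The two new stereocentres of 7 (C4a by inversion, C8a retained from the epoxide) need no control because DBU removes tert-butyldimethylsilanol by E1cB elimination and leaves C6 as the only stereocentre of 8. The selectivity needed is migration of the ring carbon instead of hydride, which the trans relation of epoxide and silyloxy group secures, since only then is the C4–C5 bond anti to the breaking C–O bond in the conformer with an equatorial silyloxy group. Both C4 epimers of 6 therefore converge on one enal.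

Step 6
Reactants: 8 (5R)-5-methylcyclohex-1-ene-1-carbaldehyde; 9 methyl acetoacetate
Product: 12 methyl (4aR,6R,8aS)-6-methyl-2-oxo-1,2,4a,5,6,7,8,8a-octahydronaphthalene-1-carboxylate (C1 epimers and enol form), via Michael adduct 10 (not isolated), via aldol adduct 11 (not isolated)
Conditions: 9-amino-9-deoxy-epi-quinine (20 mol %), 2-fluorobenzoic acid (40 mol %), toluene, 40 °C; then p-TsOH·H2O (10 mol %), 60 °C
Reagents that add atoms: none
Why: Iminium activation lets the β-keto ester add to C8a in a Michael reaction, axially and cis to the C6 methyl (catalyst and half-chair control matched); the transient aldehyde should settle as the isomer with formyl group and side chain both equatorial (the cis aldehyde needs the side chain axial or the formyl group syn-axial to the methyl), and the methyl ketone closes ring A by intramolecular aldol condensation (amine-catalysed Robinson-type annulation).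

Step 7
Reactants: 12 methyl (4aR,6R,8aS)-6-methyl-2-oxo-1,2,4a,5,6,7,8,8a-octahydronaphthalene-1-carboxylate
Product: 13 methyl (1R,4aR,6R,8aS)-1,6-dimethyl-2-oxo-1,2,4a,5,6,7,8,8a-octahydronaphthalene-1-carboxylate
Conditions: K2CO3, MeI, acetone, rt
Reagents that add atoms: iodomethane, CI
Why: C-Methylation of the β-keto ester enolate of the trans-fused, conformationally locked bicycle should occur axially, anti to the axial H-8a, setting quaternary C1 with the methyl axial (β) and the ester equatorial.

Step 8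
Reactants: 13 methyl (1R,4aR,6R,8aS)-1,6-dimethyl-2-oxo-1,2,4a,5,6,7,8,8a-octahydronaphthalene-1-carboxylate
Product: 14 methyl (1R,4aR,6R,8aS)-1,6-dimethyl-2-methylidene-1,2,4a,5,6,7,8,8a-octahydronaphthalene-1-carboxylate
Conditions: Zn, CH2Br2, TiCl4, THF/CH2Cl2, 0 °C to rt
Reagents that add atoms: dibromomethane, BrCBr
Why: Takai–Lombardo methylenation; the non-basic titanium–zinc methylene reagent attacks the hindered enone carbonyl but not the ester and cannot epimerise C4a.

Step 9
Reactants: 14 methyl (1R,4aR,6R,8aS)-1,6-dimethyl-2-methylidene-1,2,4a,5,6,7,8,8a-octahydronaphthalene-1-carboxylate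
Product: 16 methyl (1R,2R,4aR,6R,8aS)-2-(hydroxymethyl)-1,6-dimethyl-1,2,4a,5,6,7,8,8a-octahydronaphthalene-1-carboxylate, via alkylborane 15 (not isolated)
Conditions: 9-BBN, THF, 0 °C to rt; then 30% H2O2, aq NaOAc
Reagents that add atoms: hydrogen peroxide, OO
Why: Hydroboration–oxidation; 9-BBN should add only to the 1,1-disubstituted exocyclic alkene, boron to the terminal carbon and hydrogen to C2 from the α face opposite the axial C1 methyl, so that the hydroxymethyl group ends β and equatorial.

Step 10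
Reactants: 16 methyl (1R,2R,4aR,6R,8aS)-2-(hydroxymethyl)-1,6-dimethyl-1,2,4a,5,6,7,8,8a-octahydronaphthalene-1-carboxylate
Product: 17 methyl (1R,2R,4aR,6R,8aS)-2-formyl-1,6-dimethyl-1,2,4a,5,6,7,8,8a-octahydronaphthalene-1-carboxylate
Conditions: Dess–Martin periodinane, NaHCO3, CH2Cl2, 0 °C
Reagents that add atoms: none
Why: Dess–Martin oxidation under buffered, non-basic conditions should leave the epimerisable β,γ-unsaturated aldehyde intact.

Step 11
Reactants: 17 methyl (1R,2R,4aR,6R,8aS)-2-formyl-1,6-dimethyl-1,2,4a,5,6,7,8,8a-octahydronaphthalene-1-carboxylate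
Product: 18 methyl (1R,2S,4aR,6R,8aS)-2-[(E)-2-iodoethenyl]-1,6-dimethyl-1,2,4a,5,6,7,8,8a-octahydronaphthalene-1-carboxylate
Conditions: CrCl2, CHI3, THF/1,4-dioxane, 0 °C to rt
Reagents that add atoms: iodoform, IC(I)I
Why: Takai olefination; the geminal dichromium species from iodoform adds to the aldehyde and eliminates to the (E)-vinyl iodide (the C2 descriptor changes by priority only).

Step 12
Reactants: 18 methyl (1R,2S,4aR,6R,8aS)-2-[(E)-2-iodoethenyl]-1,6-dimethyl-1,2,4a,5,6,7,8,8a-octahydronaphthalene-1-carboxylate; 19 (E)-prop-1-en-1-ylboronic acid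
Product: 20 methyl (1R,2R,4aR,6R,8aS)-1,6-dimethyl-2-[(1E,3E)-penta-1,3-dien-1-yl]-1,2,4a,5,6,7,8,8a-octahydronaphthalene-1-carboxylate
Conditions: Pd(PPh3)4 (5 mol %), K3PO4, THF/H2O, 50 °C
Reagents that add atoms: none
Why: Suzuki–Miyaura coupling proceeds with retention of both alkene geometries and gives the (1E,3E)-diene.

Step 13
Reactants: 20 methyl (1R,2R,4aR,6R,8aS)-1,6-dimethyl-2-[(1E,3E)-penta-1,3-dien-1-yl]-1,2,4a,5,6,7,8,8a-octahydronaphthalene-1-carboxylate
Product: 21 [(1R,2R,4aR,6R,8aS)-1,6-dimethyl-2-[(1E,3E)-penta-1,3-dien-1-yl]-1,2,4a,5,6,7,8,8a-octahydronaphthalen-1-yl]methanol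
Conditions: i-Bu2AlH (3 equiv), CH2Cl2, −78 to 0 °C; H2O work-up
Reagents that add atoms: none
Why: Hydride reduction of the neopentyl ester to the primary alcohol; the diene and the ring alkene are inert.

Step 14
Reactants: 21 [(1R,2R,4aR,6R,8aS)-1,6-dimethyl-2-[(1E,3E)-penta-1,3-dien-1-yl]-1,2,4a,5,6,7,8,8a-octahydronaphthalen-1-yl]methanol
Product: 22 (1R,2R,4aR,6R,8aS)-1,6-dimethyl-2-[(1E,3E)-penta-1,3-dien-1-yl]-1,2,4a,5,6,7,8,8a-octahydronaphthalene-1-carbaldehyde
Conditions: Dess–Martin periodinane, CH2Cl2, rt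
Reagents that add atoms: none
Why: Dess–Martin oxidation to the non-enolisable neopentyl aldehyde.

Step 15
Reactants: 22 (1R,2R,4aR,6R,8aS)-1,6-dimethyl-2-[(1E,3E)-penta-1,3-dien-1-yl]-1,2,4a,5,6,7,8,8a-octahydronaphthalene-1-carbaldehyde; 23 S-tert-butyl thioacetate
Product: 24 S-tert-butyl 3-[(1R,2R,4aR,6R,8aS)-1,6-dimethyl-2-[(1E,3E)-penta-1,3-dien-1-yl]-1,2,4a,5,6,7,8,8a-octahydronaphthalen-1-yl]-3-hydroxypropanethioate (both carbinol epimers)
Conditions: LiN(i-Pr)2, THF, −78 °C (enolate of 23 formed first); aq NH4Cl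
Reagents that add atoms: none
Why: Aldol addition of the lithium thioester enolate to the hindered aldehyde; the new carbinol centre is removed in the next step.

Step 16
Reactants: 24 β-hydroxy thioester
Product: 25 S-tert-butyl 3-[(1R,2R,4aR,6R,8aS)-1,6-dimethyl-2-[(1E,3E)-penta-1,3-dien-1-yl]-1,2,4a,5,6,7,8,8a-octahydronaphthalen-1-yl]-3-oxopropanethioate
Conditions: Dess–Martin periodinane, CH2Cl2, rt
Reagents that add atoms: none
Why: Dess–Martin oxidation of the β-hydroxy thioester gives the β-keto thioester.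

Step 17
Reactants: 25 β-keto thioester; 26 L-threonine methyl ester hydrochloride
Product: 27 methyl N-{3-[(1R,2R,4aR,6R,8aS)-1,6-dimethyl-2-[(1E,3E)-penta-1,3-dien-1-yl]-1,2,4a,5,6,7,8,8a-octahydronaphthalen-1-yl]-3-oxopropanoyl}-L-threoninate
Conditions: AgOCOCF3, Et3N, THF, 0 °C to rt
Reagents that add atoms: none
Why: Silver-assisted aminolysis of the thioester; the thiophilic silver salt activates the S-tert-butyl group and the free amine is acylated in preference to the secondary hydroxyl, leaving both amino acid stereocentres untouched.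

Step 18
Reactants: 27 β-keto amide
Product: 28 (5S)-3-{[(1R,2R,4aR,6R,8aS)-1,6-dimethyl-2-[(1E,3E)-penta-1,3-dien-1-yl]-1,2,4a,5,6,7,8,8a-octahydronaphthalen-1-yl]carbonyl}-4-hydroxy-5-[(1R)-1-hydroxyethyl]-1,5-dihydro-2H-pyrrol-2-one (target)
Conditions: NaOMe (3 equiv), MeOH, rt, short reaction time; then aq HCl
Reagents that add atoms: none
Why: Lacey–Dieckmann cyclisation; the doubly activated methylene attacks the methyl ester to close the 3-acyltetramic acid, whose stabilised enolate should protect C5 from epimerisation.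

**Compound list**

1 | (R)-citronellal, (3R)-3,7-dimethyloct-6-enal | O=CC[C@H](C)CCC=C(C)C | starting material
2 | vinylmagnesium bromide | C=C[Mg]Br | starting material
3 | (5R)-5,9-dimethyldeca-1,8-dien-3-ol (both C3 epimers) | C=CC(O)C[C@H](C)CCC=C(C)C | intermediate
4 | tert-butyl{[(5R)-5,9-dimethyldeca-1,8-dien-3-yl]oxy}dimethylsilane (both C3 epimers) | C=CC(O[Si](C)(C)C(C)(C)C)C[C@H](C)CCC=C(C)C | intermediate
5 | tert-butyl(dimethyl){[(6R)-6-methylcyclohept-2-en-1-yl]oxy}silane (both C1 epimers) | CC(C)(C)[Si](C)(C)OC1C=CCC[C@@H](C)C1 | intermediate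
6 | tert-butyl(dimethyl){[(4R)-4-methyl-8-oxabicyclo[5.1.0]octan-2-yl]oxy}silane, epoxide trans to the silyloxy group (both C2 epimers) | CC(C)(C)[Si](C)(C)OC1C2OC2CC[C@@H](C)C1 | intermediate
7 | (5R)-2-[(tert-butyldimethylsilyl)oxy]-5-methylcyclohexane-1-carbaldehyde, formyl and silyloxy cis (both such diastereomers), not isolated | O=CC1C(O[Si](C)(C)C(C)(C)C)CC[C@@H](C)C1 | intermediate
8 | (5R)-5-methylcyclohex-1-ene-1-carbaldehyde | O=CC1=CCC[C@@H](C)C1 | intermediate
9 | methyl acetoacetate | COC(=O)CC(C)=O | starting material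
10 | methyl 2-[(1S,2S,4R)-2-formyl-4-methylcyclohexyl]-3-oxobutanoate (epimeric at the butanoate C2), not isolated | O=C[C@H]1C[C@H](C)CC[C@@H]1C(C(C)=O)C(=O)OC | intermediate
11 | methyl (4aS,6R,8aS)-4-hydroxy-6-methyl-2-oxodecahydronaphthalene-1-carboxylate (C1 and C4 epimers), not isolated | O=C1CC(O)[C@H]2C[C@H](C)CC[C@@H]2C1C(=O)OC | intermediate
12 | methyl (4aR,6R,8aS)-6-methyl-2-oxo-1,2,4a,5,6,7,8,8a-octahydronaphthalene-1-carboxylate (C1 epimers and enol form) | O=C1C=C[C@H]2C[C@H](C)CC[C@@H]2C1C(=O)OC | intermediate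
13 | methyl (1R,4aR,6R,8aS)-1,6-dimethyl-2-oxo-1,2,4a,5,6,7,8,8a-octahydronaphthalene-1-carboxylate | O=C1C=C[C@H]2C[C@H](C)CC[C@@H]2[C@@]1(C)C(=O)OC | intermediate
14 | methyl (1R,4aR,6R,8aS)-1,6-dimethyl-2-methylidene-1,2,4a,5,6,7,8,8a-octahydronaphthalene-1-carboxylate | C=C1C=C[C@H]2C[C@H](C)CC[C@@H]2[C@@]1(C)C(=O)OC | intermediate
15 | methyl (1S,2R,4aR,6R,8aS)-2-[(9-borabicyclo[3.3.1]nonan-9-yl)methyl]-1,6-dimethyl-1,2,4a,5,6,7,8,8a-octahydronaphthalene-1-carboxylate, not isolated | C(B1C2CCCC1CCC2)[C@@H]1C=C[C@H]2C[C@H](C)CC[C@@H]2[C@@]1(C)C(=O)OC | intermediate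
16 | methyl (1R,2R,4aR,6R,8aS)-2-(hydroxymethyl)-1,6-dimethyl-1,2,4a,5,6,7,8,8a-octahydronaphthalene-1-carboxylate | OC[C@@H]1C=C[C@H]2C[C@H](C)CC[C@@H]2[C@@]1(C)C(=O)OC | intermediate
17 | methyl (1R,2R,4aR,6R,8aS)-2-formyl-1,6-dimethyl-1,2,4a,5,6,7,8,8a-octahydronaphthalene-1-carboxylate | O=C[C@@H]1C=C[C@H]2C[C@H](C)CC[C@@H]2[C@@]1(C)C(=O)OC | intermediate
18 | methyl (1R,2S,4aR,6R,8aS)-2-[(E)-2-iodoethenyl]-1,6-dimethyl-1,2,4a,5,6,7,8,8a-octahydronaphthalene-1-carboxylate | I/C=C/[C@@H]1C=C[C@H]2C[C@H](C)CC[C@@H]2[C@@]1(C)C(=O)OC | intermediate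
19 | (E)-prop-1-en-1-ylboronic acid | C/C=C/B(O)O | starting material
20 | methyl (1R,2R,4aR,6R,8aS)-1,6-dimethyl-2-[(1E,3E)-penta-1,3-dien-1-yl]-1,2,4a,5,6,7,8,8a-octahydronaphthalene-1-carboxylate | C/C=C/C=C/[C@@H]1C=C[C@H]2C[C@H](C)CC[C@@H]2[C@@]1(C)C(=O)OC | intermediate
21 | [(1R,2R,4aR,6R,8aS)-1,6-dimethyl-2-[(1E,3E)-penta-1,3-dien-1-yl]-1,2,4a,5,6,7,8,8a-octahydronaphthalen-1-yl]methanol | C/C=C/C=C/[C@@H]1C=C[C@H]2C[C@H](C)CC[C@@H]2[C@@]1(C)CO | intermediate
22 | (1R,2R,4aR,6R,8aS)-1,6-dimethyl-2-[(1E,3E)-penta-1,3-dien-1-yl]-1,2,4a,5,6,7,8,8a-octahydronaphthalene-1-carbaldehyde | C/C=C/C=C/[C@@H]1C=C[C@H]2C[C@H](C)CC[C@@H]2[C@@]1(C)C=O | intermediate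
23 | S-tert-butyl thioacetate | CC(=O)SC(C)(C)C | starting material
24 | S-tert-butyl 3-[(1R,2R,4aR,6R,8aS)-1,6-dimethyl-2-[(1E,3E)-penta-1,3-dien-1-yl]-1,2,4a,5,6,7,8,8a-octahydronaphthalen-1-yl]-3-hydroxypropanethioate (both carbinol epimers) | C/C=C/C=C/[C@@H]1C=C[C@H]2C[C@H](C)CC[C@@H]2[C@@]1(C)C(O)CC(=O)SC(C)(C)C | intermediate
25 | S-tert-butyl 3-[(1R,2R,4aR,6R,8aS)-1,6-dimethyl-2-[(1E,3E)-penta-1,3-dien-1-yl]-1,2,4a,5,6,7,8,8a-octahydronaphthalen-1-yl]-3-oxopropanethioate | C/C=C/C=C/[C@@H]1C=C[C@H]2C[C@H](C)CC[C@@H]2[C@@]1(C)C(=O)CC(=O)SC(C)(C)C | intermediate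
26 | L-threonine methyl ester hydrochloride | COC(=O)[C@H]([C@@H](C)O)N.Cl | starting material
27 | methyl N-{3-[(1R,2R,4aR,6R,8aS)-1,6-dimethyl-2-[(1E,3E)-penta-1,3-dien-1-yl]-1,2,4a,5,6,7,8,8a-octahydronaphthalen-1-yl]-3-oxopropanoyl}-L-threoninate | C/C=C/C=C/[C@@H]1C=C[C@H]2C[C@H](C)CC[C@@H]2[C@@]1(C)C(=O)CC(=O)N[C@@H]([C@@H](C)O)C(=O)OC | intermediate
28 | (5S)-3-{[(1R,2R,4aR,6R,8aS)-1,6-dimethyl-2-[(1E,3E)-penta-1,3-dien-1-yl]-1,2,4a,5,6,7,8,8a-octahydronaphthalen-1-yl]carbonyl}-4-hydroxy-5-[(1R)-1-hydroxyethyl]-1,5-dihydro-2H-pyrrol-2-one | C/C=C/C=C/[C@@H]1C=C[C@H]2C[C@H](C)CC[C@@H]2[C@@]1(C)C(=O)C1=C(O)[C@H]([C@@H](C)O)NC1=O | target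

**Step count and risks**

Total step count: 18. Longest linear sequence: 18 steps (from 1).

Steps most likely to fail:

1. Step 6. The α-branched enal may form the iminium ion slowly and Knoevenagel condensation at the aldehyde may compete. The trans ring fusion may also erode through epimerization at C4a, because the C6 methyl has to become axial in the trans-fused product and this removes much of the usual preference. Fallback, from 8 back to 12: the Michael addition is run under Brønsted-base control and the ring is closed irreversibly by olefination instead of aldol condensation. Enal 8 and methyl 4-(dimethoxyphosphoryl)-3-oxobutanoate (COC(=O)CC(=O)CP(=O)(OC)OC) with catalytic DBU in THF should give methyl 4-(dimethoxyphosphoryl)-2-[(1S,2S,4R)-2-formyl-4-methylcyclohexyl]-3-oxobutanoate F1 by axial attack cis to the methyl. F1 is closed at once with LiCl and i-Pr2NEt in MeCN (intramolecular Horner–Wadsworth–Emmons olefination) to 12, so that the product is not exposed to an amine that can epimerise it.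

2. Step 5. Hydride migration may take the place of ring-carbon migration (the minor cis epoxide can only react this way), or the epoxide may open at the remote carbon. Fallback, from 5 back to 8: the leaving group is changed from epoxide oxygen to bromide. NBS in wet THF should give, by anti opening of the bromonium ion at the carbon remote from the silyloxy group, (5R)-2-bromo-3-[(tert-butyldimethylsilyl)oxy]-5-methylcycloheptan-1-ol F2. AgBF4 in CH2Cl2 then abstracts bromide with migration of the antiperiplanar ring carbon and loss of the silyl group to give (5R)-2-hydroxy-5-methylcyclohexane-1-carbaldehyde F3. MsCl and Et3N dehydrate F3 to 8.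

3. Step 11. The hindered β,γ-unsaturated aldehyde may react incompletely, and enolization by the chromium species may epimerise C2 or move the ring double bond. Fallback, from 17 back to 20 (no new compound, F0): the diene is made in one operation by Julia–Kocienski olefination with 5-[(E)-but-2-en-1-ylsulfonyl]-1-phenyl-1H-tetrazole (C/C=C/CS(=O)(=O)c1nnnn1-c1ccccc1). The sulfone is deprotonated first with KN(SiMe3)2 in DME at −60 °C and the aldehyde is then added, followed by iodine-catalysed isomerisation of any (1Z) isomer; this bypasses step 12.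

Further compounds
F1 | step 6 | methyl 4-(dimethoxyphosphoryl)-2-[(1S,2S,4R)-2-formyl-4-methylcyclohexyl]-3-oxobutanoate | O=C[C@H]1C[C@H](C)CC[C@@H]1C(C(=O)OC)C(=O)CP(=O)(OC)OC
F2 | step 5 | (5R)-2-bromo-3-[(tert-butyldimethylsilyl)oxy]-5-methylcycloheptan-1-ol (bromine trans to both oxygens) | CC(C)(C)[Si](C)(C)OC1C(Br)C(O)CC[C@@H](C)C1
F3 | step 5 | (5R)-2-hydroxy-5-methylcyclohexane-1-carbaldehyde | O=CC1C(O)CC[C@@H](C)C1
F0 | step 11 | none | none
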